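Atom labels C1–C10 follow daucane numbering throughout: C1 quaternary methyl carbon, C2 and C3 ring CH2, C4 isopropyl carbinol, C5 ring-fusion CH, C6 ester carbinol, C7 CH2, C8 methyl-bearing alkene carbon, C9 alkene CH, C10 CH2. In the azulene-based names C1 = 8a, C2 = 1, C3 = 2, C4 = 3, C5 = 3a, C6 = 4, C7 = 5, C8 = 6, C9 = 7, C10 = 8.

## Analysis of the target

The target is the 3,4-dimethoxybenzoate of a trans-fused bicyclo[5.3.0]decene diol: a cyclopentane (C1–C5) fused along C1–C5 to a cycloheptene (C5–C10, C1) with its only alkene at C8=C9. Four contiguous stereocentres are present: C1 (R, quaternary, methyl), C4 (R, tertiary carbinol with isopropyl), C5 (S, ring-fusion hydrogen) and C6 (S, ester carbinol). The angular methyl and the C4 hydroxyl lie on one face; the isopropyl group, H5 and the C6 ester oxygen lie on the other, so the ring fusion is trans and the two oxygens are anti. The tertiary C4 hydroxyl is β to C6, so every C6 ketone on the way is a tertiary aldol that can suffer retro-aldol cleavage or dehydration. The C8=C9 alkene is β,γ to C6 and slips into conjugation with a C6 carbonyl, and the ester is base-labile. The difficulty is concentrated at C5, which is flanked by two fully substituted carbons, and at C1, which must be set in the absolute sense while a seven-membered ring with one exactly placed alkene is built. The strategy rests on one feature: C5–C10, with the oxygen on C6 and the methyl on C8, are the six carbons of a 2-methoxy-4-methylphenyl ring (C5 ipso, C6 methoxy-bearing, C10 the free ortho carbon), and C1 is a single extra carbon bonded to both C5 and C10, the pattern left by a carbene that has added to an arene and expanded it.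

## Retrosynthetic reasoning

**Ester C–O bond.** Target 27 is cut at the ester into diol 25 and acid chloride 26. The ester is the most base-sensitive group and the secondary C6 hydroxyl can be acylated beside the tertiary C4 hydroxyl without protection, so this bond is made last.

**C6–H bond.** Diol 25 goes back to β-hydroxy ketone 24. The forward reduction must bring hydride to the β face of C6, the face that carries the angular methyl and the C4 oxygen and that external reagents avoid; delivery from the C4 hydroxyl itself solves this and is the reason the C4 oxygen is free at that stage.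

**C2–H bonds.** C2 carries nothing in the target, but the ring-forming step needs a carbonyl there. Ketone 24 is therefore traced through thionocarbonate 23 to the C2 alcohol 22. The radical deoxygenation is placed after the seven-membered ring has lost its extra unsaturation, because a C2 radical next to a C1 that still carries vinyl groups would rearrange by 1,2-vinyl shift.

**C7–H and C10–H bonds.** A C8=C9 alkene flanked by two methylene groups and β,γ to a C6 ketone is the product of 1,6-reduction of a 2,4-dienone followed by kinetic α-protonation, which leads from 22 back to dienone 20. The conjugated position of C5 next to the dienolate is not involved, so C5 and the C4 oxygen are safe.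

**C4–O–Si bond, C5–H bond and C6 carbonyl.** Dienone 20 comes from its silyl ether 19, and 19 from the methyl enol ether 18 by hydrolysis. Here C5 receives its hydrogen and the ring fusion is set. The C4 oxygen must stay silylated during this step, since a free tertiary allylic alcohol beside an enol ether would ionise and be lost. Alcohol 18 comes from ketone 17 by carbonyl reduction, done first so that no acceptor group activates the ring system toward acid or base.

**C1–C5 and C1–C10 bonds (key disconnection).** Azulenone 17 is opened to diazoketone 14: C1 becomes a methyl-bearing carbene carbon and C5–C10 an anisole ring. No other disconnection forms both rings and the quaternary centre at once from an intermediate in which C4 already carries its oxygen and isopropyl group and the arene already carries the C6 oxygen and the C8 methyl. The forward reaction has to add the carbene to C5 and C10 (not to the methoxy-bearing C6), on the arene face dictated by C4, and must outrun C–H insertion and hydride shift.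

**C1–C2 bond.** Diazoketone 14 is cut between the carbonyl carbon and the diazo carbon into acid 12 and a two-carbon diazoalkane. The acid has to be activated without free acid being released, because the benzylic silyl ether is acid-labile.

**C3–C4 bond and the C4 stereocentre.** Acid 12 goes back through salt 9 and racemic acid 8 to ester 7, made from ketone 4 and bromoester 5 through zinc enolate 6. An aryl isopropyl ketone offers no reliably enantioselective acetate addition, so the tertiary carbinol is made racemic and resolved at the acid stage. This is the only stereocentre that has to be bought; all others derive from it.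

**Aryl–C4 bond.** Ketone 4 is cut into aryllithium 3, from bromide 1, and amide 2. Starting from the bromide fixes the acyl group ortho to methoxy and para to methyl, which direct metalation or acylation of the unbrominated arene would not do cleanly.

## Alternatives that were turned down

**Alternative 1:** The seven-membered ring is made from 2,5-dimethylanisole A1 by inserting one carbon (C5) between C6 and C1. A1 is reduced to its 1,4-dihydro enol ether A2; a dihalocarbene adds to the enol-ether double bond, and opening of the dihalocyclopropane with loss of the O-methyl group gives 2-bromo-3,6-dimethylcyclohepta-2,5-dien-1-one A3.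
- For: in two or three cheap steps A3 already holds the C6 carbonyl, the C8 methyl and the C8=C9 alkene flanked by C7H2 and C10H2. On this point it is stronger than the chosen route, which must reduce a triene down to that alkene.
- Against: A3 is achiral, so C1 would have to be created by an enantioselective conjugate addition to a β,β-disubstituted α-bromoenone, and the whole five-membered ring with the C4 carbinol (bonds C1–C2 and C4–C5) would still have to be annulated. A3 is one loss of HBr away from an aromatic troponoid and its skipped alkene moves easily into conjugation, so the basic and nucleophilic reagents needed for the annulation threaten it.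
- Comparison: the chosen strategy gives up the ready-made alkene but forms both rings and C1 in one step, under the control of a C4 centre that is already complete.

**Alternative 2:** The C1–C5 bond of the five-membered ring is cut and C1 is taken from (S)-citronellol A4. A4 is converted into the silyl-protected isopropyl ketone A5; a lithiated silyldiazomethane turns the ketone into an alkylidene carbene, which inserts into the tertiary C1–H bond with retention and gives cyclopentene A6.
- For: the absolute configuration of the quaternary C1 comes from the chiral pool through a stereospecific insertion. This is more secure than the chosen route, which relies on a resolution and a diastereoselective ring closure.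
- Against: only the five-membered ring is made. The seven-membered ring still needs two C–C bonds (C5–C6 and a closure in the C7–C9 region), and C4, C5 and C6 must all be set afterwards from a trisubstituted alkene whose C5 is neopentyl; oxygen at C4 and carbon at C5 have to be added syn across it. The step count after the key step is clearly higher.
- Comparison: the chosen strategy sets C1 less securely but closes the seven-membered ring in the same step and brings the C6 oxygen, the C8 methyl and the complete C4 carbinol in with the precursor.

**Alternative 3:** The bonds C5–C1 and C9–C10 are formed by photocycloaddition and the ring is then expanded. The enolised acylcyclopentanone A7, which carries a tethered 1,1-disubstituted alkene, is irradiated; the cyclobutanol formed fragments by retro-aldol cleavage of C5–C9 to the hydroazulenedione A8.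
- For: like the chosen route it forms the five-membered ring and the seven-membered ring in one operation and sets C1. It leaves a saturated seven-membered ring with a C9 ketone beside the C8 methyl carbon, a direct handle for the C8=C9 alkene, and a C4 ketone for the isopropyl group. It has no surplus unsaturation or extra oxygen to remove, and on this point it is as strong as or stronger than the chosen route.
- Against: A8 has no oxygen at C6; it would have to be introduced late, next to an epimerisable ring fusion. The isopropyl group must be added to a hindered, enolisable C4 ketone with the right facial sense, the two ketones must be told apart, and the stereocentre that steers the photocycloaddition (C8) is destroyed later.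
- Comparison: the chosen strategy needs more redox adjustment after ring formation, but the C6 oxygen, the C4 carbinol with its isopropyl group and the C8 methyl are all in place before the key step.

Key step: step 7

Assumption: the (R)-acid forms the less soluble salt with one enantiomer of 1-phenylethylamine; whichever a screen shows this to be is used in step 4.
Remark: compounds 18 to 23 are carried as mixtures of C2 epimers (C2 becomes CH2 in step 13), so C2 is left undefined in their SMILES.

## Route

Step 1
Reactants: 1 1-bromo-2-methoxy-4-methylbenzene; 2 N-methoxy-N,2-dimethylpropanamide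
Product: 4 1-(2-methoxy-4-methylphenyl)-2-methylpropan-1-one, via aryllithium 3 (not isolated)
Conditions: n-BuLi, THF, −78 °C; then 2, −78 → 0 °C; aq. NH4Cl
Reagents that add atoms: none
Why: Bromine–lithium exchange places the acyl group unambiguously ortho to methoxy and para to methyl, and the N-methoxy-N-methylamide stops at the ketone through its chelated tetrahedral adduct (Weinreb ketone synthesis).

Step 2
Reactants: 4 1-(2-methoxy-4-methylphenyl)-2-methylpropan-1-one; 5 ethyl bromoacetate
Product: 7 ethyl rac-3-hydroxy-3-(2-methoxy-4-methylphenyl)-4-methylpentanoate, via Reformatsky reagent 6 (not isolated)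
Conditions: Zn dust (TMSCl-activated), THF, 65 °C; aq. NH4Cl
Reagents that add atoms: none
Why: Reformatsky reaction; the weakly basic zinc enolate adds to the hindered aryl isopropyl ketone, whose only α-hydrogen is a shielded methine, instead of enolising it, and the carbinol carbon (C4 of the target) forms as a racemate.

Step 3
Reactants: 7 ethyl rac-3-hydroxy-3-(2-methoxy-4-methylphenyl)-4-methylpentanoate
Product: 8 rac-3-hydroxy-3-(2-methoxy-4-methylphenyl)-4-methylpentanoic acid
Conditions: LiOH·H2O, THF–MeOH–H2O, 25 °C; then 1 M HCl to pH 3, 0 °C
Reagents that add atoms: lithium hydroxide, [Li+].[OH-]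
Why: Saponification; the ester of a tertiary aldol is cleaved at room temperature without retro-aldol, and the acidification is kept cold and mild because the benzylic tertiary alcohol on the electron-rich ring ionises in strong acid.

Step 4
Reactants: 8 rac-3-hydroxy-3-(2-methoxy-4-methylphenyl)-4-methylpentanoic acid
Product: 9 1-phenylethylammonium (R)-3-hydroxy-3-(2-methoxy-4-methylphenyl)-4-methylpentanoate
Conditions: 1-phenylethylamine (1 equiv, the enantiomer that delivers the (R)-acid as the less soluble salt), EtOAc–EtOH, crystallise; recrystallise to constant rotation
Reagents that add atoms: 1-phenylethylamine, CC(N)c1ccccc1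
Why: Classical resolution through diastereomeric ammonium salts, the standard way to resolve 3-aryl-3-hydroxyalkanoic acids; it fixes the absolute configuration at C4, from which every other stereocentre is later derived.

Step 5
Reactants: 9 1-phenylethylammonium (R)-3-hydroxy-3-(2-methoxy-4-methylphenyl)-4-methylpentanoate
Product: 12 (R)-3-(2-methoxy-4-methylphenyl)-4-methyl-3-(triethylsilyloxy)pentanoic acid, via free hydroxy acid 10 (not isolated), via bis-silyl compound 11 (not isolated)
Conditions: aq. citric acid/EtOAc (amine washed out); TESOTf (2.5 equiv), 2,6-lutidine, CH2Cl2, −78 → 0 °C; then K2CO3, MeOH–H2O, 0 °C; work-up at pH 4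
Reagents that add atoms: triethylsilyl trifluoromethanesulfonate, CC[Si](CC)(CC)OS(=O)(=O)C(F)(F)F
Why: The silyl triflate with 2,6-lutidine silylates both the carboxyl group and the hindered tertiary hydroxyl, and carbonate methanolysis then cleaves only the silyl ester. A triethylsilyl ether is chosen over a trimethylsilyl ether because it must survive the buffered acid of step 9; it also keeps the C4 oxygen from O–H insertion and, being hindered and weakly basic, from ylide formation with the carbene.

Step 6
Reactants: 12 (R)-3-(2-methoxy-4-methylphenyl)-4-methyl-3-(triethylsilyloxy)pentanoic acid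
Product: 14 (R)-2-diazo-5-(2-methoxy-4-methylphenyl)-6-methyl-5-(triethylsilyloxy)heptan-3-one, via acid chloride 13 (not isolated)
Conditions: 1-chloro-N,N,2-trimethylprop-1-en-1-amine, CH2Cl2, 0 °C; then CH3CHN2 (3 equiv, from N-ethyl-N-nitrosourea/KOH), Et2O, −20 → 0 °C
Reagents that add atoms: diazoethane, CC=[N+]=[N-]
Why: The α-chloroenamine makes acid chloride 13 without releasing HCl, so the acid-labile benzylic silyl ether survives; acylation of diazoethane then gives the α-methyl diazoketone, a second equivalent of diazoethane taking up the HCl formed.

Step 7
Reactants: 14 (R)-2-diazo-5-(2-methoxy-4-methylphenyl)-6-methyl-5-(triethylsilyloxy)heptan-3-one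
Product: 17 (3R,8aR)-4-methoxy-6,8a-dimethyl-3-(propan-2-yl)-3-(triethylsilyloxy)-3,8a-dihydroazulen-1(2H)-one, via rhodium carbenoid 15 (not isolated), via norcaradiene 16 (not isolated)
Conditions: Rh2(OAc)4 (1 mol %), CH2Cl2, 40 °C, slow addition of 14
Reagents that add atoms: none
Why: Dirhodium tetraacetate expels N2 from 14 and gives the electrophilic carbenoid 15, whose carbene carbon C1 adds across the ipso carbon C5 and the free ortho carbon C10 to give norcaradiene 16, which opens by disrotatory six-electron electrocyclic cleavage of the C5–C10 bond to cycloheptatriene 17; this is the intramolecular Buchner reaction of an α-methyl α-diazoketone with a tethered arene, a known route to 8a-methylazulenones. The five-membered ring closes in the cyclopropanation itself, through the C1–C5 bond, the C2–C3–C4 tether bringing the carbene onto the ipso carbon; the seven-membered ring arises by one-carbon expansion of the benzene ring, through the C1–C10 bond and the electrocyclic opening. The only new stereocentre, C1, is controlled by C4: in the addition the C4–C3 bond stands roughly perpendicular to the arene, and of the two other C4 substituents the one that lies in the arene plane beside the ortho methoxy group ends up cis to the C1 methyl. Allylic 1,3-strain with that methoxy group allows only the small oxygen in this position, so the isopropyl group points to the face opposite the carbene and the methyl on C1 becomes cis to the silyloxy group and anti to isopropyl, the same sense as the known trans preference of benzylic-substituted substrates. Addition to C10 and not to the methoxy-bearing C6 follows from the substitution of that carbon. Insertion into the isopropyl methine C–H bond and 1,2-hydride shift are held back by the strongly activated ipso carbon (ortho methoxy, para methyl), the electrophilic carboxylate catalyst, the methyl rather than higher alkyl carbene substituent and slow addition. The methoxy group of the arene is thereby turned into the C6 enol ether, the aryl methyl into the C8 methyl, and the carbene methyl into the angular methyl.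

Step 8
Reactants: 17 (3R,8aR)-4-methoxy-6,8a-dimethyl-3-(propan-2-yl)-3-(triethylsilyloxy)-3,8a-dihydroazulen-1(2H)-one
Product: 18 (3R,8aR)-4-methoxy-6,8a-dimethyl-3-(propan-2-yl)-3-(triethylsilyloxy)-1,2,3,8a-tetrahydroazulen-1-ol
Conditions: NaBH4, MeOH–CH2Cl2, −20 → 0 °C
Reagents that add atoms: none
Why: Borohydride reduction of the cyclopentanone; removing the C2 carbonyl at once takes away the acceptor that makes the norcaradiene valence isomer a push–pull cyclopropane and makes the C3 hydrogens acidic (β-elimination of the silyloxy group), so the acid step that follows is safe. The new C2 centre is not controlled and does not matter.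

Step 9
Reactants: 18 (3R,8aR)-4-methoxy-6,8a-dimethyl-3-(propan-2-yl)-3-(triethylsilyloxy)-1,2,3,8a-tetrahydroazulen-1-ol
Product: 19 (3R,3aR,8aR)-1-hydroxy-6,8a-dimethyl-3-(propan-2-yl)-3-(triethylsilyloxy)-2,3,3a,8a-tetrahydroazulen-4(1H)-one
Conditions: AcOH–NaOAc buffer (pH ≈ 4.5, 2 M acetate), THF–H2O, 25 °C
Reagents that add atoms: water, O
Why: Enol ether hydrolysis by rate-limiting C-protonation at C5, which is general-acid catalysed, so a concentrated weak-acid buffer should favour it over the specific-acid-catalysed ionisation of the allylic C4–O bond (the Stork–Danheiser-type loss of the C4 oxygen), which the silyl ether further slows. The proton should enter C5 on the convex α face of the boat-shaped cycloheptatriene, opposite the axial angular methyl and the silyloxy group, which sets the trans ring fusion (H5 cis to isopropyl); this is also the epimer that keeps C6 away from the isopropyl group.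

Step 10
Reactants: 19 (3R,3aR,8aR)-1-hydroxy-6,8a-dimethyl-3-(propan-2-yl)-3-(triethylsilyloxy)-2,3,3a,8a-tetrahydroazulen-4(1H)-one
Product: 20 (3R,3aR,8aR)-1,3-dihydroxy-6,8a-dimethyl-3-(propan-2-yl)-2,3,3a,8a-tetrahydroazulen-4(1H)-one
Conditions: HF·pyridine, pyridine, THF, 0 → 25 °C
Reagents that add atoms: none
Why: Buffered, non-basic fluoride cleavage of the tertiary silyl ether; it is done at the robust dienone stage because the β,γ-enone made next would not tolerate basic fluoride, and the freed tertiary aldol is not exposed to base.

Step 11
Reactants: 20 (3R,3aR,8aR)-1,3-dihydroxy-6,8a-dimethyl-3-(propan-2-yl)-2,3,3a,8a-tetrahydroazulen-4(1H)-one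
Product: 22 (3R,3aR,8aR)-1,3-dihydroxy-6,8a-dimethyl-3-(propan-2-yl)-2,3,3a,5,8,8a-hexahydroazulen-4(1H)-one, via lithium dienolate 21 (not isolated)
Conditions: Li (6 equiv), NH3(l)–THF, t-BuOH (1 equiv), −78 °C; then solid NH4Cl, −78 °C
Reagents that add atoms: none
Why: Dissolving-metal 1,6-reduction of a 2,4-dienone: the radical anion is protonated at the terminal carbon C10, the dienolate 21 resists further reduction, and kinetic protonation by NH4Cl occurs at the α-carbon C7, leaving the alkene at C8=C9 (the course known for steroidal 4,6-dien-3-ones giving 5-en-3-ones). C5 is not part of the dienolate, so the ring fusion and the C4 oxygen are untouched, and no new stereocentre is formed.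

Step 12
Reactants: 22 (3R,3aR,8aR)-1,3-dihydroxy-6,8a-dimethyl-3-(propan-2-yl)-2,3,3a,5,8,8a-hexahydroazulen-4(1H)-one
Product: 23 O-[(3R,3aR,8aR)-3-hydroxy-6,8a-dimethyl-4-oxo-3-(propan-2-yl)-1,2,3,3a,4,5,8,8a-octahydroazulen-1-yl] O-phenyl carbonothioate
Conditions: PhOC(S)Cl, pyridine, CH2Cl2, 0 → 25 °C
Reagents that add atoms: O-phenyl chlorothionoformate, S=C(Cl)Oc1ccccc1
Why: Acylation of the secondary C2 hydroxyl under pyridine, mild enough for the β,γ-enone; the tertiary C4 hydroxyl does not react.

Step 13
Reactants: 23 O-[(3R,3aR,8aR)-3-hydroxy-6,8a-dimethyl-4-oxo-3-(propan-2-yl)-1,2,3,3a,4,5,8,8a-octahydroazulen-1-yl] O-phenyl carbonothioate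
Product: 24 (3R,3aR,8aR)-3-hydroxy-6,8a-dimethyl-3-(propan-2-yl)-2,3,3a,5,8,8a-hexahydroazulen-4(1H)-one
Conditions: Bu3SnH, AIBN (cat.), toluene, 90 °C
Reagents that add atoms: none
Why: Barton–McCombie deoxygenation; the C2 radical now has no π bond on the substituents of the neighbouring C1, which is why this step follows the diene reduction (at the triene or dienone stage a 1,2-vinyl shift through a cyclopropylcarbinyl radical would compete). The neutral conditions leave the β,γ-enone and the aldol unit intact.

Step 14
Reactants: 24 (3R,3aR,8aR)-3-hydroxy-6,8a-dimethyl-3-(propan-2-yl)-2,3,3a,5,8,8a-hexahydroazulen-4(1H)-one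
Product: 25 (3R,3aS,4S,8aR)-6,8a-dimethyl-3-(propan-2-yl)-1,2,3,3a,4,5,8,8a-octahydroazulene-3,4-diol
Conditions: Me4NBH(OAc)3, MeCN–AcOH, −25 °C
Reagents that add atoms: none
Why: Hydroxyl-directed reduction of Evans–Saksena type: an acetate on boron is exchanged for the C4 hydroxyl and hydride is passed on through a six-membered transition state to the β face of C6, the face on which the axial C4 oxygen sits, giving the 6α-alcohol (H6 β, anti to H5). An external hydride would instead attack the α face, away from the angular methyl and the C4 oxygen.

Step 15
Reactants: 25 (3R,3aS,4S,8aR)-6,8a-dimethyl-3-(propan-2-yl)-1,2,3,3a,4,5,8,8a-octahydroazulene-3,4-diol; 26 3,4-dimethoxybenzoyl chloride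
Product: 27 (3R,3aS,4S,8aR)-3-hydroxy-6,8a-dimethyl-3-(propan-2-yl)-1,2,3,3a,4,5,8,8a-octahydroazulen-4-yl 3,4-dimethoxybenzoate
Conditions: Et3N, DMAP (cat.), CH2Cl2, 0 → 25 °C
Reagents that add atoms: none
Why: DMAP-catalysed acylation; only the secondary C6 hydroxyl reacts, the tertiary C4 hydroxyl being inert under these conditions, and the base-sensitive ester is introduced last.

## Compound list

1 | 1-bromo-2-methoxy-4-methylbenzene (2-bromo-5-methylanisole) | COc1cc(C)ccc1Br | starting material
2 | N-methoxy-N,2-dimethylpropanamide | CC(C)C(=O)N(C)OC | starting material
3 | (2-methoxy-4-methylphenyl)lithium | [Li]c1ccc(C)cc1OC | intermediate (not isolated)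
4 | 1-(2-methoxy-4-methylphenyl)-2-methylpropan-1-one | COc1cc(C)ccc1C(=O)C(C)C | intermediate
5 | ethyl bromoacetate | CCOC(=O)CBr | starting material
6 | ethyl (bromozincio)acetate (Reformatsky reagent) | CCOC(=O)C[Zn]Br | intermediate (not isolated)
7 | ethyl rac-3-hydroxy-3-(2-methoxy-4-methylphenyl)-4-methylpentanoate | COc1cc(C)ccc1C(O)(C(C)C)CC(=O)OCC | intermediate
8 | rac-3-hydroxy-3-(2-methoxy-4-methylphenyl)-4-methylpentanoic acid | COc1cc(C)ccc1C(O)(C(C)C)CC(=O)O | intermediate
9 | 1-phenylethylammonium (R)-3-hydroxy-3-(2-methoxy-4-methylphenyl)-4-methylpentanoate (single diastereomer; configuration of the amine not encoded in the SMILES here or in step 4) | COc1cc(C)ccc1[C@](O)(C(C)C)CC(=O)[O-].CC([NH3+])c1ccccc1 | intermediate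
10 | (R)-3-hydroxy-3-(2-methoxy-4-methylphenyl)-4-methylpentanoic acid | COc1cc(C)ccc1[C@](O)(C(C)C)CC(=O)O | intermediate (not isolated)
11 | triethylsilyl (R)-3-(2-methoxy-4-methylphenyl)-4-methyl-3-(triethylsilyloxy)pentanoate | COc1cc(C)ccc1[C@](O[Si](CC)(CC)CC)(C(C)C)CC(=O)O[Si](CC)(CC)CC | intermediate (not isolated)
12 | (R)-3-(2-methoxy-4-methylphenyl)-4-methyl-3-(triethylsilyloxy)pentanoic acid | COc1cc(C)ccc1[C@](O[Si](CC)(CC)CC)(C(C)C)CC(=O)O | intermediate
13 | (R)-3-(2-methoxy-4-methylphenyl)-4-methyl-3-(triethylsilyloxy)pentanoyl chloride | COc1cc(C)ccc1[C@](O[Si](CC)(CC)CC)(C(C)C)CC(=O)Cl | intermediate (not isolated)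
14 | (R)-2-diazo-5-(2-methoxy-4-methylphenyl)-6-methyl-5-(triethylsilyloxy)heptan-3-one | COc1cc(C)ccc1[C@](O[Si](CC)(CC)CC)(C(C)C)CC(=O)C(C)=[N+]=[N-] | intermediate
15 | dirhodium tetraacetate carbenoid of 14, carbene carbon C1 on rhodium (bridging acetates drawn as terminal) | COc1cc(C)ccc1[C@](O[Si](CC)(CC)CC)(C(C)C)CC(=O)C(C)=[Rh](OC(C)=O)(OC(C)=O)[Rh](OC(C)=O)OC(C)=O | intermediate (not isolated)
16 | norcaradiene valence isomer of 17 (cyclopropane C1–C5–C10, methyl on C1 over the cyclohexadiene ring) | COC1=CC(C)=C[C@@H]2[C@@]3(C)C(=O)C[C@@](O[Si](CC)(CC)CC)(C(C)C)[C@@]123 | intermediate (not isolated)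
17 | (3R,8aR)-4-methoxy-6,8a-dimethyl-3-(propan-2-yl)-3-(triethylsilyloxy)-3,8a-dihydroazulen-1(2H)-one | COC1=C2[C@](O[Si](CC)(CC)CC)(C(C)C)CC(=O)[C@]2(C)C=CC(C)=C1 | intermediate
18 | (3R,8aR)-4-methoxy-6,8a-dimethyl-3-(propan-2-yl)-3-(triethylsilyloxy)-1,2,3,8a-tetrahydroazulen-1-ol (C2 epimers, daucane numbering) | COC1=C2[C@](O[Si](CC)(CC)CC)(C(C)C)CC(O)[C@]2(C)C=CC(C)=C1 | intermediate
19 | (3R,3aR,8aR)-1-hydroxy-6,8a-dimethyl-3-(propan-2-yl)-3-(triethylsilyloxy)-2,3,3a,8a-tetrahydroazulen-4(1H)-one (trans-fused, C2 epimers) | O=C1C=C(C)C=C[C@@]2(C)C(O)C[C@@](O[Si](CC)(CC)CC)(C(C)C)[C@H]12 | intermediate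
20 | (3R,3aR,8aR)-1,3-dihydroxy-6,8a-dimethyl-3-(propan-2-yl)-2,3,3a,8a-tetrahydroazulen-4(1H)-one (C2 epimers) | O=C1C=C(C)C=C[C@@]2(C)C(O)C[C@@](O)(C(C)C)[C@H]12 | intermediate
21 | lithium dienolate of 22 (C6–O–Li, C6=C7, C8=C9; both hydroxyls as lithium alkoxides) | [Li]OC1=CC(C)=CC[C@@]2(C)C(O[Li])C[C@@](O[Li])(C(C)C)[C@H]12 | intermediate (not isolated)
22 | (3R,3aR,8aR)-1,3-dihydroxy-6,8a-dimethyl-3-(propan-2-yl)-2,3,3a,5,8,8a-hexahydroazulen-4(1H)-one (C2 epimers) | O=C1CC(C)=CC[C@@]2(C)C(O)C[C@@](O)(C(C)C)[C@H]12 | intermediate
23 | O-[(3R,3aR,8aR)-3-hydroxy-6,8a-dimethyl-4-oxo-3-(propan-2-yl)-1,2,3,3a,4,5,8,8a-octahydroazulen-1-yl] O-phenyl carbonothioate (C2 epimers) | O=C1CC(C)=CC[C@@]2(C)C(OC(=S)Oc3ccccc3)C[C@@](O)(C(C)C)[C@H]12 | intermediate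
24 | (3R,3aR,8aR)-3-hydroxy-6,8a-dimethyl-3-(propan-2-yl)-2,3,3a,5,8,8a-hexahydroazulen-4(1H)-one | O=C1CC(C)=CC[C@@]2(C)CC[C@@](O)(C(C)C)[C@H]12 | intermediate
25 | (3R,3aS,4S,8aR)-6,8a-dimethyl-3-(propan-2-yl)-1,2,3,3a,4,5,8,8a-octahydroazulene-3,4-diol | O[C@H]1CC(C)=CC[C@@]2(C)CC[C@@](O)(C(C)C)[C@H]12 | intermediate
26 | 3,4-dimethoxybenzoyl chloride | COc1ccc(C(=O)Cl)cc1OC | starting material
27 | (3R,3aS,4S,8aR)-3-hydroxy-6,8a-dimethyl-3-(propan-2-yl)-1,2,3,3a,4,5,8,8a-octahydroazulen-4-yl 3,4-dimethoxybenzoate | COc1ccc(C(=O)O[C@H]2CC(C)=CC[C@@]3(C)CC[C@@](O)(C(C)C)[C@H]23)cc1OC | target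

## Step count and least certain steps

Total step count: 15. Longest linear sequence: 15 steps (1 to 27); acid chloride 26 enters in the last step.

**Step 7 (key step).** What is most likely to go wrong is diversion of the carbenoid into the tertiary C–H bond of the isopropyl group (a 1,5-insertion that competes with arene addition), together with incomplete discrimination between the two arene faces. Fallback, setting out from 14 and coming back at 17: the ring closure is run with [Cu(MeCN)4]PF6 and a C2-symmetric bis(oxazoline) ligand, 2,2'-(propane-2,2-diyl)bis(4-phenyl-4,5-dihydrooxazole), in the enantiomeric form that reinforces the bias of C4. Copper carbenoids of this kind add to arenes but do not insert into unactivated C–H bonds, and the choice of arene face is handed from the substrate alone to a chiral catalyst (matched double stereodifferentiation). No new compound is made (F0).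

**Step 9.** What is most likely to go wrong is delivery of the proton to the β face of C5, which gives the cis-fused ketone; the two faces are each flanked by one large group and the preference is not secure. A second possible loss is ionisation at C4, against which the buffer is the safeguard. Fallback, setting out from 18 and coming back at 20: the cis-fused epimer (3R,3aS,8aR)-1-hydroxy-6,8a-dimethyl-3-(propan-2-yl)-3-(triethylsilyloxy)-2,3,3a,8a-tetrahydroazulen-4(1H)-one F1 is desilylated with HF·pyridine to the cis-fused hydroxy dienone F2. F2 is then equilibrated with catalytic DBU in CH2Cl2 at 0 °C. C5 is the only enolisable position of the dienone, and only the trans-fused epimer 20 can hold the hydrogen bond from the C4 hydroxyl to the C6 carbonyl while keeping C6 away from the isopropyl group. This replaces kinetic protonation by thermodynamic control.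

**Step 11.** What is most likely to go wrong is protonation of the dienolate at C9 or later migration of the alkene into conjugation with the C6 carbonyl, and over-reduction if lithium survives the quench. Fallback, setting out from 20 and coming back at 22: catalytic 1,4-hydrogenation of the cisoid diene with (naphthalene)Cr(CO)3 and H2 in THF. It adds hydrogen to C7 and C10 and leaves the cis alkene at C8=C9 under neutral conditions with no enolate on the way. No new compound is made (F0).

**Step 14.** What is most likely to go wrong is slow exchange of the hindered tertiary hydroxyl onto boron, so that undirected hydride attack on the open α face erodes the selectivity, or migration of the alkene in the acidic medium. Fallback, setting out from 24 and coming back at 27: the ketone is reduced from the open α face with LiBH(s-Bu)3 in THF at −78 °C to the 6β-alcohol, (3R,3aS,4R,8aR)-6,8a-dimethyl-3-(propan-2-yl)-1,2,3,3a,4,5,8,8a-octahydroazulene-3,4-diol F3. A Mitsunobu esterification with 3,4-dimethoxybenzoic acid (PPh3, diisopropyl azodicarboxylate, toluene) then inverts C6 and gives the target directly.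

**Step 4.** What is most likely to go wrong is that the diastereomeric salts do not differ enough in solubility, so that the crystals stay enriched instead of pure. Fallback, setting out from 7 and coming back at 10: ester 7 is separated on a chiral stationary phase (cellulose tris(3,5-dimethylphenylcarbamate)) and the ethyl (R)-3-hydroxy-3-(2-methoxy-4-methylphenyl)-4-methylpentanoate F4 is saponified with LiOH as in step 3 to acid 10, which enters step 5 at the silylation.

## Further compounds

F0 | step 7 | none | none
F1 | step 9 | (3R,3aS,8aR)-1-hydroxy-6,8a-dimethyl-3-(propan-2-yl)-3-(triethylsilyloxy)-2,3,3a,8a-tetrahydroazulen-4(1H)-one (cis-fused C5 epimer of 19) | O=C1C=C(C)C=C[C@@]2(C)C(O)C[C@@](O[Si](CC)(CC)CC)(C(C)C)[C@@H]12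
F2 | step 9 | (3R,3aS,8aR)-1,3-dihydroxy-6,8a-dimethyl-3-(propan-2-yl)-2,3,3a,8a-tetrahydroazulen-4(1H)-one (cis-fused C5 epimer of 20) | O=C1C=C(C)C=C[C@@]2(C)C(O)C[C@@](O)(C(C)C)[C@@H]12
F0 | step 11 | none | none
F3 | step 14 | (3R,3aS,4R,8aR)-6,8a-dimethyl-3-(propan-2-yl)-1,2,3,3a,4,5,8,8a-octahydroazulene-3,4-diol (C6 epimer of 25) | O[C@@H]1CC(C)=CC[C@@]2(C)CC[C@@](O)(C(C)C)[C@H]12
F4 | step 4 | ethyl (R)-3-hydroxy-3-(2-methoxy-4-methylphenyl)-4-methylpentanoate | COc1cc(C)ccc1[C@](O)(C(C)C)CC(=O)OCC
A1 | alternative 1 | 2,5-dimethylanisole | COc1cc(C)ccc1C
A2 | alternative 1 | 1-methoxy-2,5-dimethylcyclohexa-1,4-diene | COC1=C(C)CC=C(C)C1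
A3 | alternative 1 | 2-bromo-3,6-dimethylcyclohepta-2,5-dien-1-one | CC1=CCC(C)=C(Br)C(=O)C1
A4 | alternative 2 | (S)-citronellol | C[C@@H](CCC=C(C)C)CCO
A5 | alternative 2 | (S)-8-[(tert-butyldimethylsilyl)oxy]-2,6-dimethyloctan-3-one | CC(C)C(=O)CC[C@H](C)CCO[Si](C)(C)C(C)(C)C
A6 | alternative 2 | (R)-tert-butyl[2-(3-isopropyl-1-methylcyclopent-2-en-1-yl)ethoxy]dimethylsilane | CC(C)C1=C[C@@](C)(CCO[Si](C)(C)C(C)(C)C)CC1
A7 | alternative 3 | (5R)-5-methyl-2-(4-methylpent-4-enoyl)cyclopentan-1-one | C[C@@H]1CCC(C(=O)CCC(C)=C)C1=O
A8 | alternative 3 | 3a,6-dimethyloctahydroazulene-1,5-dione | C[C@@H]1CCC2C(=O)CC[C@]2(C)CC1=O
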